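With a small charge of substrate, fed in two portions to a stirred flask where solid reagent is suspected of dissolving to partner, and partner of turning substrate into target and by-product, I asked first how steep the target's line was and what would bend it.

| setting | Monday's | Friday's | blue | teal | amber | green |
|---|---|---|---|---|---|---|
| substrate | 4 mM (in portions, 2) | 4 mM (in portions, 2) | 4.0 mM (in portions, 2) | 8.0 mM (in portions, 2) | 15 mM (in portions, 2) | 30 mM (in portions, 2) |
| solid reagent | 6.4 mM | 19 mM | 9.60 mM | 9.60 mM | 9.60 mM | 9.60 mM |
| remark | run made earlier; portions every 12 min | run made earlier; portions every 12 min | the portions of substrate follow each other after 12 min, the first at the start | the portions of substrate follow each other after 12 min, the first at the start | the portions of substrate follow each other after 12 min, the first at the start | the portions of substrate follow each other after 12 min, the first at the start |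
| time |  |  | 25 min | 25 min | 25 min | 25 min |

| Monday's: time / min | Monday's: target / % | Friday's: time / min | Friday's: target / % |
|---|---|---|---|
| 2.00 | 0 | 0.667 | 0 |
| 4.00 | 3.8 | 1.50 | 0 |
| 6.00 | 6.2 | 4.00 | 3.0 |
| 8.00 | 11.0 | 8.00 | 10.8 |

(each reading ± 1 percentage point)

- amounts and yields of by-product count crystals too
- given per volume of solution although it is solid: crystals, solid reagent
- what was read earlier has a scatter of 1 percentage point, one standard deviation
- on the list of suspects stand: solid reagent <-> partner; substrate -> decomposition product; crystals <-> by-product; substrate + partner <-> target + by-product
- at the start none of the solid reagent is in solution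
- "hardly changes" means that all values lie within two and a half points (for a concentration: within two and a half percent of the largest)

- amount of target at the end, in percent of the substrate charged for blue, teal, amber, green, in this order
- how the row runs (rises, then falls / hardly changes / rises all the way / falls, then rises / falls all the way)

Friday's flask held 2.97 times Monday's solid reagent, yet at 8.00 min the two read 11.0% and 10.8% of the charge. Monday's target was still unseen at 2.00 min. So I took one slope from that lag to their mean, a reading that carries their scatter, as a fraction of the charge:

slope = 0.0182 min⁻¹

That slope came from half the charge. I assumed the second portion would make the line twice as steep: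

0.0182 min⁻¹ × (12 min − 2.00 min) + 2 × 0.0182 min⁻¹ × (25 min − 12 min) = 65.4%

I called this the straight-line yield, the fraction of the charge that the early rate, stepped up at the second portion, reaches by the end if the line stays straight.

I looked at two things that could bend it. Substrate gets used up: at a pseudo-first-order pace of 0.0363 min⁻¹, the portions give 47.1%, a factor of 0.720 on the line. The way back could slow it too, but rising readings put no figure on that, so I gave it factor one. In green, the solid reagent allows 32.0% of the charge, one for one, less than that. I committed to 47.1% for blue, teal and amber, and 32.0% for green.

The forecast said 45%, 43%, 38% and 25%, falls all the way, holding that at higher charge “by-product build-up and limited dissolution lower it”.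

The flasks gave 49.3%, 37.5%, 31.0% and 22.2%: falls all the way.

    solid reagent ⇌ partner, rate k1*(cs1 - [partner]) while solid is left; crystals form when [partner] > cs1 (solubility = 14.0 mM, k = 5.79 × 10⁻⁴ s⁻¹)
    substrate → decomposition product (k = 3.56 × 10⁻⁶ s⁻¹)
    crystals ⇌ by-product, rate k3*(cs3 - [by-product]) while solid is left; crystals form when [by-product] > cs3 (solubility = 2.90 mM, k = 0.0160 s⁻¹)
    substrate + partner ⇌ target + by-product (K = 0.320, k = 0.329 M⁻¹ s⁻¹)

Blue reached 0.754 of the straight-line yield. The return of target + by-product to substrate + partner is the main reason for what blue's target lacks of the whole charge, 55% of what is missing: the same run without it gives 77.3% against 49.3%, past 65.4% itself. Green, held against the smaller of 65.4% and 32.0%, reached 0.694 of it. The return is a part of that shortfall, for green without it gives 31.2% against 22.2%.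

The earlier runs and the new flask are simulated with constants of no real substance; the scatter is artificial.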